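## Retrosynthetic overview

1. The butenolide is made last from an allyl group on C9 (hydroformylation, glyoxylic acid annulation, reduction); the aryl propanoate comes from a C19 acrylate and 4-iodophenol.
2. Key disconnection: the 6α-hydroxy-Δ5(10) core 17 comes from the isomeric tertiary alcohol 15 by ionisation at C9, 1,2-shift of the angular allyl group from C10 to C9, and return of oxygen at C6 of the resulting allyl cation.
3. 15 comes from the Wieland–Miescher-type enedione 6: a silyl dienol ether masks the ring A enone, then C8 methylation, C9 methyl addition and C4 hydroxymethylation anti to the allyl group.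
4. 6 comes from cyclohexane-1,3-dione, allyl bromide and ethyl vinyl ketone by asymmetric Robinson annulation.
5. Ring order: ring B (the dione) is present first, ring A is closed in step 2, the decalin is re-wired in step 7, the butenolide ring is closed in steps 9–10.

Assumption: positions carry the diterpenoid (halimane) numbering C1–C20 of the target; α is the face of the C9 side chain and the 6-OH, β the face of the C8/C9 methyls and of C19; compounds 1, 2, 4, 14, 18 and 20 are taken to be catalogue chemicals.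

## Route

Step 1
Reactants: 1 cyclohexane-1,3-dione; 2 allyl bromide (3-bromoprop-1-ene)
Product: 3 2-(prop-2-en-1-yl)cyclohexane-1,3-dione
Conditions: KOH (1.0 equiv), Cu powder (cat.), H2O, 0 → 23 °C
Reagents that add atoms: none
Why: C-allylation of the potassium enolate of a cyclic 1,3-dione with a reactive allylic halide in water (Stetter-type alkylation) is the standard entry to 2-allyl diones; no stereocentre is formed.

Step 2
Reactants: 3 2-(prop-2-en-1-yl)cyclohexane-1,3-dione; 4 pent-1-en-3-one (ethyl vinyl ketone)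
Product: 6 (8aS)-5-methyl-8a-(prop-2-en-1-yl)-3,4,8,8a-tetrahydronaphthalene-1,6(2H,7H)-dione, via achiral triketone 5 (not isolated)
Conditions: Et3N (10 mol %), EtOAc, 23 °C; evaporate; D-phenylalanine (1.0 equiv), (1S)-(+)-10-camphorsulfonic acid (0.5 equiv), DMF, 30 → 70 °C; recrystallise
Reagents that add atoms: none
Why: Michael addition followed by the amino-acid-mediated intramolecular aldol condensation (Hajos–Parrish–Eder–Sauer–Wiechert reaction, Hagiwara–Uda conditions for ethyl-ketone triketones) closes ring A; the enamine of the D-amino acid attacks one enantiotopic ring carbonyl, which fixes the quaternary C10 as the mirror image of the L-series (allyl α, descriptor S because allyl outranks the ring CH2).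

Step 3
Reactants: 6 (8aS)-5-methyl-8a-(prop-2-en-1-yl)-3,4,8,8a-tetrahydronaphthalene-1,6(2H,7H)-dione
Product: 8 (8aS)-5-methyl-8a-(prop-2-en-1-yl)-6-[(trimethylsilyl)oxy]-3,7,8,8a-tetrahydronaphthalen-1(2H)-one, via potassium dienolate 7 (not isolated)
Conditions: KOt-Bu (1.05 equiv), THF, 0 °C; Me3SiCl (1.3 equiv), −78 °C; non-aqueous work-up
Reagents that add atoms: chlorotrimethylsilane, C[Si](C)(C)Cl
Why: Thermodynamic deprotonation removes the vinylogous γ-proton of the ring A enone (the most acidic C–H) and O-silylation of the extended dienolate gives the 3-silyloxy-3,5-diene (silyl dienol ether formation), which masks the enone so that the C9 ketone is the only carbonyl left and stores the dienolate for step 5; no new stereocentre.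

Step 4
Reactants: 8 (8aS)-5-methyl-8a-(prop-2-en-1-yl)-6-[(trimethylsilyl)oxy]-3,7,8,8a-tetrahydronaphthalen-1(2H)-one
Product: 10 (2S,8aS)-2,5-dimethyl-8a-(prop-2-en-1-yl)-6-[(trimethylsilyl)oxy]-3,7,8,8a-tetrahydronaphthalen-1(2H)-one, via lithium enolate 9 (not isolated)
Conditions: LiN(i-Pr)2 (1.1 equiv), THF, −78 °C; MeI (1.5 equiv), −78 → −30 °C
Reagents that add atoms: iodomethane, CI
Why: Kinetic enolate alkylation of the only ketone (C10 is quaternary, so the enolate can only form towards C8); MeI enters C8 on the β-face, anti to the pseudo-axial α-allyl group two atoms away, giving the 8β (equatorial, also thermodynamic) methyl, 8S.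

Step 5
Reactants: 10 (2S,8aS)-2,5-dimethyl-8a-(prop-2-en-1-yl)-6-[(trimethylsilyl)oxy]-3,7,8,8a-tetrahydronaphthalen-1(2H)-one
Product: 13 (1S,4aS,5R,6S)-5-hydroxy-1-(hydroxymethyl)-1,5,6-trimethyl-4a-(prop-2-en-1-yl)-3,4,4a,5,6,7-hexahydronaphthalen-2(1H)-one, via C9 lithium alkoxide 11 (not isolated), via dilithium dienolate 12 (not isolated)
Conditions: MeLi (2.3 equiv), THF, −78 → 23 °C; monomeric HCHO (from cracked paraformaldehyde, THF, 5 equiv), −78 °C; AcOH, −78 °C
Reagents that add atoms: methyllithium, [Li]C; formaldehyde, C=O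
Why: The first MeLi adds to the C9 ketone anti to the allyl group (9β-methyl, 9α-OH; this centre is erased in step 7), the second cleaves the Si–O bond (Stork–House regiospecific enolate generation from a silyl enol ether), and the lithium dienolate undergoes a kinetic α-aldol with formaldehyde at C4 on the β-face, anti to the angular α-allyl group, setting C4 as S (CH2OH β, methyl α).

Step 6
Reactants: 13 (1S,4aS,5R,6S)-5-hydroxy-1-(hydroxymethyl)-1,5,6-trimethyl-4a-(prop-2-en-1-yl)-3,4,4a,5,6,7-hexahydronaphthalen-2(1H)-one; 14 acryloyl chloride (prop-2-enoyl chloride)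
Product: 15 [(1S,4aS,5R,6S)-5-hydroxy-1,5,6-trimethyl-2-oxo-4a-(prop-2-en-1-yl)-1,2,3,4,4a,5,6,7-octahydronaphthalen-1-yl]methyl prop-2-enoate
Conditions: Et3N (1.5 equiv), DMAP (5 mol %), CH2Cl2, −20 °C
Reagents that add atoms: none
Why: Nucleophile-catalysed O-acylation is selective for the primary C19 alcohol over the hindered tertiary C9 alcohol, and the ester stops C19–OH from trapping the cation of step 7 as a cyclic ether; no stereocentre is affected.

Step 7
Reactants: 15 [(1S,4aS,5R,6S)-5-hydroxy-1,5,6-trimethyl-2-oxo-4a-(prop-2-en-1-yl)-1,2,3,4,4a,5,6,7-octahydronaphthalen-1-yl]methyl prop-2-enoate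
Product: 17 [(1S,5R,6S,8S)-8-hydroxy-1,5,6-trimethyl-2-oxo-5-(prop-2-en-1-yl)-1,2,3,4,5,6,7,8-octahydronaphthalen-1-yl]methyl prop-2-enoate, via C9 perrhenate ester 16 (not isolated)
Conditions: Re2O7 (5 mol %), H2O (1 equiv), (CF3)2CHOH/CH2Cl2 (1:4), 0 → 23 °C
Reagents that add atoms: none
Why: Proposed new method: Re2O7-catalysed dehydrative 1,2-alkyl shift with 1,4-return of the hydroxyl group (a net isomerisation), in which perrhenate ester 16 ionises at C9 in the fluorinated alcohol, the axial C10–allyl σ-bond (parallel to the empty C9 orbital) migrates suprafacially on the α-face because an unstabilised tertiary cation becomes the C10–C5–C6 allyl cation, so the C10 stereocentre is transferred to C9 (9R, methyl β, allyl α), and perrhenate returns to the allyl termini, equilibrates by the known 1,3-oxo-metal shift and is hydrolysed to the more stable secondary 6α-alcohol (6S; OH pseudo-axial, clear of the C4 substituents and trans to the 8β-methyl, tetrasubstituted alkene); the closest known reaction types are the Re2O7-catalysed 1,3-transposition of allylic alcohols and the acid-mediated Wagner–Meerwein backbone (friedo) rearrangement of decalin terpenoids that ends by elimination.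

Step 8
Reactants: 17 [(1S,5R,6S,8S)-8-hydroxy-1,5,6-trimethyl-2-oxo-5-(prop-2-en-1-yl)-1,2,3,4,5,6,7,8-octahydronaphthalen-1-yl]methyl prop-2-enoate; 18 4-iodophenol
Product: 19 [(1S,5R,6S,8S)-8-hydroxy-1,5,6-trimethyl-2-oxo-5-(prop-2-en-1-yl)-1,2,3,4,5,6,7,8-octahydronaphthalen-1-yl]methyl 3-(4-hydroxyphenyl)propanoate
Conditions: CoBr2 (10 mol %), 2,2′-bipyridine (10 mol %), Mn powder (3 equiv), H2O (3 equiv), CF3CO2H (5 mol %), DMF/pyridine (9:1), 60 °C
Reagents that add atoms: none
Why: Cobalt-catalysed reductive conjugate addition of an aryl halide to an acrylate (arylcobalt 1,4-addition, protonation by water, Mn as terminal reductant) builds the aryl propanoate without phenol protection, the terminal acrylate being far more reactive than the allyl and tetrasubstituted alkenes; no stereocentre is affected.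

Step 9
Reactants: 19 [(1S,5R,6S,8S)-8-hydroxy-1,5,6-trimethyl-2-oxo-5-(prop-2-en-1-yl)-1,2,3,4,5,6,7,8-octahydronaphthalen-1-yl]methyl 3-(4-hydroxyphenyl)propanoate; 20 glyoxylic acid (oxoacetic acid, used as the monohydrate)
Product: 22 [(1S,5R,6S,8S)-8-hydroxy-5-[2-(2-hydroxy-5-oxo-2,5-dihydrofuran-3-yl)ethyl]-1,5,6-trimethyl-2-oxo-1,2,3,4,5,6,7,8-octahydronaphthalen-1-yl]methyl 3-(4-hydroxyphenyl)propanoate, via linear aldehyde 21 (not isolated)
Conditions: Rh(acac)(CO)2 (1 mol %), BiPhePhos (2 mol %), CO/H2 (1:1, 10 bar), toluene, 60 °C; vent; then 20 (1.5 equiv), morpholine hydrochloride (1.2 equiv), 1,4-dioxane/H2O (4:1), 80 °C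
Reagents that add atoms: carbon monoxide, [C-]#[O+]
Why: Linear-selective rhodium/bisphosphite hydroformylation of the only monosubstituted alkene, then amine-salt-mediated aldol condensation of the aldehyde α-CH2 with glyoxylic acid and ring closure (the industrial route to 4-alkyl-5-hydroxybutenolides), gives the pseudo-acid as an inconsequential epimer mixture at the hemiacetal carbon; the allylic 6-alcohol is the thermodynamic isomer and survives the aqueous weakly acidic medium.

Step 10
Reactants: 22 [(1S,5R,6S,8S)-8-hydroxy-5-[2-(2-hydroxy-5-oxo-2,5-dihydrofuran-3-yl)ethyl]-1,5,6-trimethyl-2-oxo-1,2,3,4,5,6,7,8-octahydronaphthalen-1-yl]methyl 3-(4-hydroxyphenyl)propanoate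
Product: 24 [(1S,5R,6S,8S)-8-hydroxy-1,5,6-trimethyl-2-oxo-5-[2-(5-oxo-2,5-dihydrofuran-3-yl)ethyl]-1,2,3,4,5,6,7,8-octahydronaphthalen-1-yl]methyl 3-(4-hydroxyphenyl)propanoate, via (Z)-hydroxy acid 23 (not isolated)
Conditions: NaBH4 (1.2 equiv), EtOH/CH2Cl2 (3:7), −78 → −30 °C; then 2 M HCl, 23 °C
Reagents that add atoms: none
Why: Borohydride opens the pseudo-acid to its (Z)-formyl acrylate form and reduces the aldehyde chemoselectively at low temperature (aldehyde over the hindered α-quaternary C3 ketone, Ward-type conditions), and acid closes hydroxy acid 23 to the butenolide (standard 5-hydroxybutenolide reduction); no stereocentre is touched.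

## Compound list

1 | cyclohexane-1,3-dione | O=C1CCCC(=O)C1 | starting material
2 | allyl bromide (3-bromoprop-1-ene) | C=CCBr | starting material
3 | 2-(prop-2-en-1-yl)cyclohexane-1,3-dione | C=CCC1C(=O)CCCC1=O | intermediate
4 | pent-1-en-3-one (ethyl vinyl ketone) | CCC(=O)C=C | starting material
5 | 2-(3-oxopentyl)-2-(prop-2-en-1-yl)cyclohexane-1,3-dione (achiral triketone) | CCC(=O)CCC1(CC=C)C(=O)CCCC1=O | intermediate (not isolated)
6 | (8aS)-5-methyl-8a-(prop-2-en-1-yl)-3,4,8,8a-tetrahydronaphthalene-1,6(2H,7H)-dione | O=C1CC[C@@]2(CC=C)C(=O)CCCC2=C1C | intermediate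
7 | potassium extended (3,5-)dienolate of 6 | [K+].[O-]C1=C(C)C2=CCCC(=O)[C@]2(CC=C)CC1 | intermediate (not isolated)
8 | (8aS)-5-methyl-8a-(prop-2-en-1-yl)-6-[(trimethylsilyl)oxy]-3,7,8,8a-tetrahydronaphthalen-1(2H)-one | C[Si](C)(C)OC1=C(C)C2=CCCC(=O)[C@]2(CC=C)CC1 | intermediate
9 | lithium C8=C9 enolate of 8 | C[Si](C)(C)OC1=C(C)C2=CCC=C([O-])[C@]2(CC=C)CC1.[Li+] | intermediate (not isolated)
10 | (2S,8aS)-2,5-dimethyl-8a-(prop-2-en-1-yl)-6-[(trimethylsilyl)oxy]-3,7,8,8a-tetrahydronaphthalen-1(2H)-one | C[Si](C)(C)OC1=C(C)C2=CC[C@H](C)C(=O)[C@]2(CC=C)CC1 | intermediate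
11 | lithium (1R,2S,8aS)-1,2,5-trimethyl-8a-(prop-2-en-1-yl)-6-[(trimethylsilyl)oxy]-1,2,3,7,8,8a-hexahydronaphthalen-1-olate (C9 lithium alkoxide) | C[Si](C)(C)OC1=C(C)C2=CC[C@H](C)[C@@](C)([O-])[C@]2(CC=C)CC1.[Li+] | intermediate (not isolated)
12 | dilithium salt of the desilylated dienolate of 11 (C3 dienolate, C9 alkoxide) | [Li+].[Li+].[O-]C1=C(C)C2=CC[C@H](C)[C@@](C)([O-])[C@]2(CC=C)CC1 | intermediate (not isolated)
13 | (1S,4aS,5R,6S)-5-hydroxy-1-(hydroxymethyl)-1,5,6-trimethyl-4a-(prop-2-en-1-yl)-3,4,4a,5,6,7-hexahydronaphthalen-2(1H)-one | C[C@H]1CC=C2[C@@](C)(CO)C(=O)CC[C@@]2(CC=C)[C@]1(C)O | intermediate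
14 | acryloyl chloride (prop-2-enoyl chloride) | C=CC(=O)Cl | starting material
15 | [(1S,4aS,5R,6S)-5-hydroxy-1,5,6-trimethyl-2-oxo-4a-(prop-2-en-1-yl)-1,2,3,4,4a,5,6,7-octahydronaphthalen-1-yl]methyl prop-2-enoate | C[C@H]1CC=C2[C@@](C)(COC(=O)C=C)C(=O)CC[C@@]2(CC=C)[C@]1(C)O | intermediate
16 | C9 perrhenate ester of 15 | C[C@H]1CC=C2[C@@](C)(COC(=O)C=C)C(=O)CC[C@@]2(CC=C)[C@]1(C)O[Re](=O)(=O)=O | intermediate (not isolated)
17 | [(1S,5R,6S,8S)-8-hydroxy-1,5,6-trimethyl-2-oxo-5-(prop-2-en-1-yl)-1,2,3,4,5,6,7,8-octahydronaphthalen-1-yl]methyl prop-2-enoate | C[C@H]1C[C@H](O)C2=C(CCC(=O)[C@]2(C)COC(=O)C=C)[C@]1(C)CC=C | intermediate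
18 | 4-iodophenol | Oc1ccc(I)cc1 | starting material
19 | [(1S,5R,6S,8S)-8-hydroxy-1,5,6-trimethyl-2-oxo-5-(prop-2-en-1-yl)-1,2,3,4,5,6,7,8-octahydronaphthalen-1-yl]methyl 3-(4-hydroxyphenyl)propanoate | C[C@H]1C[C@H](O)C2=C(CCC(=O)[C@]2(C)COC(=O)CCc2ccc(O)cc2)[C@]1(C)CC=C | intermediate
20 | glyoxylic acid (oxoacetic acid) | O=CC(=O)O | starting material
21 | [(1S,5R,6S,8S)-8-hydroxy-1,5,6-trimethyl-2-oxo-5-(4-oxobutyl)-1,2,3,4,5,6,7,8-octahydronaphthalen-1-yl]methyl 3-(4-hydroxyphenyl)propanoate | C[C@H]1C[C@H](O)C2=C(CCC(=O)[C@]2(C)COC(=O)CCc2ccc(O)cc2)[C@]1(C)CCCC=O | intermediate (not isolated)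
22 | [(1S,5R,6S,8S)-8-hydroxy-5-[2-(2-hydroxy-5-oxo-2,5-dihydrofuran-3-yl)ethyl]-1,5,6-trimethyl-2-oxo-1,2,3,4,5,6,7,8-octahydronaphthalen-1-yl]methyl 3-(4-hydroxyphenyl)propanoate (epimer mixture at the hemiacetal carbon) | C[C@H]1C[C@H](O)C2=C(CCC(=O)[C@]2(C)COC(=O)CCc2ccc(O)cc2)[C@]1(C)CCC1=CC(=O)OC1O | intermediate
23 | (2Z)-4-hydroxy-3-{2-[(1R,2S,4S,5S)-4-hydroxy-5-({[3-(4-hydroxyphenyl)propanoyl]oxy}methyl)-1,2,5-trimethyl-6-oxo-1,2,3,4,5,6,7,8-octahydronaphthalen-1-yl]ethyl}but-2-enoic acid | C[C@H]1C[C@H](O)C2=C(CCC(=O)[C@]2(C)COC(=O)CCc2ccc(O)cc2)[C@]1(C)CC/C(CO)=C/C(=O)O | intermediate (not isolated)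
24 | [(1S,5R,6S,8S)-8-hydroxy-1,5,6-trimethyl-2-oxo-5-[2-(5-oxo-2,5-dihydrofuran-3-yl)ethyl]-1,2,3,4,5,6,7,8-octahydronaphthalen-1-yl]methyl 3-(4-hydroxyphenyl)propanoate (CNP0301014.1) | C[C@H]1C[C@H](O)C2=C(CCC(=O)[C@]2(C)COC(=O)CCc2ccc(O)cc2)[C@]1(C)CCC1=CC(=O)OC1 | target

## Step count and risks

Total step count: 10. Longest linear sequence: 10 steps (from 1; the route is fully linear, 2, 4, 14, 18 and 20 are used as bought).

The three steps most likely to fail are steps 5, 7 and 8.

The one-pot addition, desilylation and aldol of step 5 can fail through enolisation of the hindered C9 ketone by MeLi, γ-attack of formaldehyde, or retro-aldol on warming. The fallback separates the events and replaces the aldol acceptor by an alkylating agent. It sets out from 10: MeLi/CeCl3 (THF, −78 °C) followed by 1 M HCl work-up adds the C9 methyl and hydrolyses the silyl dienol ether to the enone (4aS,5R,6S)-5-hydroxy-1,5,6-trimethyl-4a-(prop-2-en-1-yl)-4,4a,5,6,7,8-hexahydronaphthalen-2(3H)-one F1. Deconjugative alkylation of its potassium dienolate (KOt-Bu, t-BuOH/THF, 0 °C) with 4-methoxybenzyl chloromethyl ether, again anti to the allyl group, gives the ether (1S,4aS,5R,6S)-5-hydroxy-1-{[(4-methoxybenzyl)oxy]methyl}-1,5,6-trimethyl-4a-(prop-2-en-1-yl)-3,4,4a,5,6,7-hexahydronaphthalen-2(1H)-one F2. DDQ (CH2Cl2/pH 7 buffer) then removes the 4-methoxybenzyl group and the route is rejoined at 13.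

The proposed rearrangement of step 7 can fail if the perrhenate does not ionise the unactivated tertiary alcohol, if the cation is diverted (homoallyl participation of the 5,6-alkene, 1,2-hydride shift from C8, ring contraction), or if the allyl cation eliminates to dienes. The fallback is a classical two-stage solvolysis with known chemistry that sets out from 15. Anhydrous HCO2H (23 °C) effects the Wagner–Meerwein backbone rearrangement under stoichiometric Brønsted-acid ionisation and traps the allyl cation as the ester [(1S,5R,6S,8S)-8-(formyloxy)-1,5,6-trimethyl-2-oxo-5-(prop-2-en-1-yl)-1,2,3,4,5,6,7,8-octahydronaphthalen-1-yl]methyl prop-2-enoate F3. Selective methanolysis of the formate (KHCO3, MeOH, 0 °C; the hindered acrylate survives) comes back to the route at 17.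

The cobalt-catalysed hydroarylation of step 8 can fail through reduction or homocoupling of the aryl iodide or isomerisation of the allyl group. The fallback forms the aryl–carbon bond by a Heck reaction and removes the extra unsaturation separately. It sets out from 17 (with 18): Pd(OAc)2, NaHCO3, n-Bu4NCl, DMF, 60 °C gives the cinnamate [(1S,5R,6S,8S)-8-hydroxy-1,5,6-trimethyl-2-oxo-5-(prop-2-en-1-yl)-1,2,3,4,5,6,7,8-octahydronaphthalen-1-yl]methyl (2E)-3-(4-hydroxyphenyl)prop-2-enoate F4. Conjugate reduction with [(Ph3P)CuH]6 (toluene, 23 °C), which leaves the isolated alkenes and the ketone alone, comes back at 19.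

## Further compounds

F1 | step 5 | (4aS,5R,6S)-5-hydroxy-1,5,6-trimethyl-4a-(prop-2-en-1-yl)-4,4a,5,6,7,8-hexahydronaphthalen-2(3H)-one | O=C1CC[C@@]2(CC=C)[C@](C)(O)[C@@H](C)CCC2=C1C
F2 | step 5 | (1S,4aS,5R,6S)-5-hydroxy-1-{[(4-methoxybenzyl)oxy]methyl}-1,5,6-trimethyl-4a-(prop-2-en-1-yl)-3,4,4a,5,6,7-hexahydronaphthalen-2(1H)-one | C[C@H]1CC=C2[C@@](C)(COCc3ccc(OC)cc3)C(=O)CC[C@@]2(CC=C)[C@]1(C)O
F3 | step 7 | [(1S,5R,6S,8S)-8-(formyloxy)-1,5,6-trimethyl-2-oxo-5-(prop-2-en-1-yl)-1,2,3,4,5,6,7,8-octahydronaphthalen-1-yl]methyl prop-2-enoate | C[C@H]1C[C@H](OC=O)C2=C(CCC(=O)[C@]2(C)COC(=O)C=C)[C@]1(C)CC=C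
F4 | step 8 | [(1S,5R,6S,8S)-8-hydroxy-1,5,6-trimethyl-2-oxo-5-(prop-2-en-1-yl)-1,2,3,4,5,6,7,8-octahydronaphthalen-1-yl]methyl (2E)-3-(4-hydroxyphenyl)prop-2-enoate | C[C@H]1C[C@H](O)C2=C(CCC(=O)[C@]2(C)COC(=O)/C=C/c2ccc(O)cc2)[C@]1(C)CC=C
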